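All constants are made up; what happens was integrated by code.

You can't keep the target in this flask for good: at equilibrium dissolved target stands at 12.7 mM, less than the solubility of 28 mM, so the crystals have to go, and the isomer is the thermodynamic product (kinetic against thermodynamic control).

    gas phase ⇌ dissolved gas, rate k1*(csat - [dissolved gas]) (k1 = 1.22 min⁻¹, csat = 17 mM)
    substrate + dissolved gas → target (k2 = 22.4 L mol⁻¹ min⁻¹)
    dissolved gas → decomposed reagent (k3 = 0.0142 min⁻¹)
    target ⇌ isomer of the product (K4 = 30.5, k4 = 0.0917 min⁻¹)
    crystals ⇌ target, rate k5*(cs5 - [target]) while solid is left; crystals form when [target] > cs5 (cs5 = 28 mM, k5 = 0.309 min⁻¹)

substrate 0.40 M; gas phase 17 mM (held); time 80 min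

- target is meant together with its crystals
- solid, in amounts per volume of the solution: crystals
- at the start none of the gas is dissolved
- run time (flask): 80 min

- birch: doubling the solubility in step 5, all else as stated
- ash: doubling the dissolution coefficient of step 5, all else as stated
- alder: doubling the saturation concentration of gas phase, all else as stated
- oak: doubling the transfer coefficient of step 1, all else as stated

- target and crystals together at 80 min, in percent of the substrate charged
- the change that raises the amount of target and crystals together at 80 min, in percent of the substrate charged most ("none" if none brings more than 2 percentage points) (birch / ash / alder / oak / none)
- amount of target and crystals together at 80 min, in percent of the substrate charged, after alder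

Here is my handover. Gas can arrive at up to 20.7 mM min⁻¹, which serves the charge in 19.3 min, shorter than the run of 80 min, so I count the substrate as converted at the start.

Let k be the forward isomerisation constant, c the dissolution coefficient, K the equilibrium constant and S the solubility. Fresh target splits, and the share k/(k+c) = 22.9% becomes isomer. While crystals stand, dissolution and isomerisation run in series, pulling the isomer towards K·S with rate constant a = kc/((k+c)K) = 0.00232 min⁻¹.

The crystal leak, the isomer this pull has made by the time of reading provided crystals still stand then, whatever the charge, is 145 mM. Adding the fresh share, decayed at the same constant, gives 221 mM of isomer when you come, so y is 44.8%.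

Leave the gas alone: alder and oak enter neither term, so yb stays at 44.8%. Don't touch birch either, which doubles K·S, the level the isomer is pulled towards while crystals stand. Take ash, which gives 49.2%, a gain of 4.4 percentage points.

The forecast gives y = 45.6%, a little above mine, best = ash and yb = 45.8%, saying “Alder and oak only speed up an already complete step”.

The simulation gives y = 45.7%, best = ash with a gain of 4.2 points, and yb = 45.8%. In this flask the relaxation half-life of the isomerisation step by itself is 7.32 min, shorter than the run. The half-life of the leak's approach is 299 min, longer than the run, and in this flask the isomer reads 54.3% at 80.0 min against 55.2% reckoned. In the neighbour flask with 0.68 M of substrate, the same leak plus the fresh share gives y = 59.7%, and that flask reads 59.6%.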